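**Retrosynthetic overview**

- Feature: ring A is a phloroglucinol nucleus in which every position differs (C5–OMe, C6–alkyl, C7–OH, C8–H) and which is fused to ring C through C4a–C8a. It is therefore built new from acyclic carbons instead of being substituted at C6 in competition with C8.
- Last disconnections: the four silyl ethers are removed and the C5–O–methyl bond is cut, leading back to a 5-hydroxy-7-silyloxyflavanone whose only free hydroxyl is the chelated C5–OH.
- Key disconnection: ring A is cut at C5–C6, C7–C8 and C4a–C5 (C8–C8a comes from a 1,2-shift in the same step) into a 6-(diazoacetyl)-2,3-dihydropyran-4-one carrying ring B and a siloxyalkyne carrying the side chain.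
- Ring C comes from 2,4-bis(silyloxy)benzaldehyde and the bis-silyl dienol ether of methyl 2,4-dioxopentanoate by catalytic asymmetric aldol–cyclocondensation, which sets C2. The siloxyalkyne comes from an Evans propargylation of a 5-methylhex-4-enoyl imide (which sets the side-chain centre), methyl addition, and oxidation of the acetylide to the ynolate with O-silylation.
- Ring order: ring B is bought, ring C is made second, ring A is made last.

Key step: step 12

Remark: ring A atoms carry flavanone numbering (C4a, C5–C8, C8a) throughout; in the monocyclic pyranones the carbons that become C4a and C8a are C5 and C6. Both stereocentres of the target are (S). TBS = tert-butyldimethylsilyl, TIPS = triisopropylsilyl, TES = triethylsilyl, TMS = trimethylsilyl.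

**Route**

Step 1
Reactants: 1 2,4-dihydroxybenzaldehyde
Product: 2 2,4-bis(tert-butyldimethylsilyloxy)benzaldehyde
Conditions: TBSCl (2.5 equiv), imidazole, DMF, 23 °C
Reagents that add atoms: tert-butyldimethylsilyl chloride, CC(C)(C)[Si](C)(C)Cl
Why: Imidazole-mediated silylation of both phenols (standard silyl ether formation) removes the acidic, chelating hydroxyls so that the aldehyde alone binds the Lewis acid in step 3.

Step 2
Reactants: 3 methyl 2,4-dioxopentanoate
Product: 5 methyl (2Z)-2,4-bis(trimethylsilyloxy)penta-2,4-dienoate, via monosilyl enol ether 4 (not isolated)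
Conditions: Me3SiOTf (2.2 equiv), Et3N, Et2O, 0 → 23 °C; used crude
Reagents that add atoms: trimethylsilyl triflate, C[Si](C)(C)OS(=O)(=O)C(F)(F)F
Why: Soft enolisation with a silyl triflate and an amine silylates the enolised C2 oxygen and then turns the methyl ketone into its silyl enol ether, giving a Danishefsky-type 1,3-dioxygenated diene whose C2=C3 geometry is lost in step 3 and is of no consequence.

Step 3
Reactants: 2 2,4-bis(tert-butyldimethylsilyloxy)benzaldehyde; 5 methyl (2Z)-2,4-bis(trimethylsilyloxy)penta-2,4-dienoate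
Product: 7 methyl (2S)-2-[2,4-bis(tert-butyldimethylsilyloxy)phenyl]-4-oxo-3,4-dihydro-2H-pyran-6-carboxylate, via silylated aldol adduct 6 (not isolated)
Conditions: Ti(OiPr)4 (10 mol %), (S)-BINOL (20 mol %), 4 Å MS, Et2O, −20 → 0 °C; then CF3CO2H, CH2Cl2, 0 °C
Reagents that add atoms: none
Why: Catalytic asymmetric Mukaiyama aldol addition of the terminal enol ether carbon to the aldehyde bound to the Ti(OiPr)4/BINOL catalyst (a formal hetero-Diels–Alder reaction) should set C2 as (S) by Si-face attack, the sense being assigned by analogy with 1-methoxy-3-silyloxybutadiene and corrected with (R)-BINOL if it proves reversed, and acid then closes ring C by attack of the carbinol oxygen on the siloxy-bearing alkene carbon with loss of the silyl oxygen.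

Step 4
Reactants: 7 methyl (2S)-2-[2,4-bis(tert-butyldimethylsilyloxy)phenyl]-4-oxo-3,4-dihydro-2H-pyran-6-carboxylate
Product: 9 (2S)-2-[2,4-bis(tert-butyldimethylsilyloxy)phenyl]-4-oxo-3,4-dihydro-2H-pyran-6-carboxylic acid, via trimethylstannyl ester 8 (not isolated)
Conditions: Me3SnOH (5 equiv), ClCH2CH2Cl, 70 °C; then cold 0.1 M HCl wash
Reagents that add atoms: trimethyltin hydroxide, C[Sn](C)(C)O
Why: Me3SnOH delivers hydroxide to the ester carbonyl under near-neutral conditions (tin hydroxide ester cleavage), which should spare the aryl silyl ethers and avoid the C3 enolate that would open ring C and erode C2.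

Step 5
Reactants: 9 (2S)-2-[2,4-bis(tert-butyldimethylsilyloxy)phenyl]-4-oxo-3,4-dihydro-2H-pyran-6-carboxylic acid
Product: 11 (2S)-2-[2,4-bis(tert-butyldimethylsilyloxy)phenyl]-6-(diazoacetyl)-2,3-dihydro-4H-pyran-4-one, via mixed carbonic anhydride 10 (not isolated)
Conditions: i-BuOCOCl, N-methylmorpholine, THF, −20 °C; then CH2N2, Et2O, 0 °C
Reagents that add atoms: diazomethane, C=[N+]=[N-]; isobutyl chloroformate, CC(C)COC(=O)Cl (retained only in 10)
Why: Acylation of diazomethane by the mixed carbonic anhydride (first stage of an Arndt–Eistert sequence) should outrun dipolar cycloaddition to the pyranone C5=C6 alkene, which the ring-oxygen donor deactivates, and it touches no stereocentre.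

Step 6
Reactants: 12 5-methylhex-4-enoic acid; 13 (4R)-4-benzyl-1,3-oxazolidin-2-one
Product: 15 (4R)-4-benzyl-3-(5-methylhex-4-enoyl)-1,3-oxazolidin-2-one, via mixed pivalic anhydride 14 (not isolated)
Conditions: t-BuCOCl, Et3N, THF, −20 °C; then 13, LiCl, 23 °C
Reagents that add atoms: pivaloyl chloride, CC(C)(C)C(=O)Cl (retained only in 14)
Why: N-acylation of the oxazolidinone by the mixed pivalic anhydride under LiCl/Et3N activation is the standard loading of the Evans auxiliary and occurs at the less hindered acyl carbon.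

Step 7
Reactants: 15 (4R)-4-benzyl-3-(5-methylhex-4-enoyl)-1,3-oxazolidin-2-one
Product: 17 (4R)-4-benzyl-3-[(2S)-5-methyl-2-(prop-2-yn-1-yl)hex-4-enoyl]-1,3-oxazolidin-2-one, via sodium enolate 16 (not isolated)
Conditions: NaN(SiMe3)2, THF, −78 °C; HC≡CCH2Br, −78 → −40 °C
Reagents that add atoms: propargyl bromide, C#CCBr; sodium bis(trimethylsilyl)amide, C[Si](C)(C)[N-][Si](C)(C)C.[Na+] (sodium retained only in 16)
Why: In this Evans alkylation the chelated (Z)-sodium enolate 16 is attacked by propargyl bromide on the face opposite the C4 benzyl group, which sets the side-chain centre as (S).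

Step 8
Reactants: 17 (4R)-4-benzyl-3-[(2S)-5-methyl-2-(prop-2-yn-1-yl)hex-4-enoyl]-1,3-oxazolidin-2-one
Product: 18 benzyl (2S)-5-methyl-2-(prop-2-yn-1-yl)hex-4-enoate
Conditions: PhCH2OLi (from PhCH2OH, n-BuLi), THF, −78 → 0 °C
Reagents that add atoms: benzyl alcohol, OCc1ccccc1
Why: Lithium benzyloxide attacks the exocyclic imide carbonyl (Evans transesterification), releasing the auxiliary for recovery without enolising the new stereocentre.

Step 9
Reactants: 18 benzyl (2S)-5-methyl-2-(prop-2-yn-1-yl)hex-4-enoate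
Product: 20 (3S)-2,6-dimethyl-3-(prop-2-yn-1-yl)hept-5-en-2-ol, via methyl ketone 19 (not isolated)
Conditions: MeMgBr (4 equiv), THF, 0 → 23 °C
Reagents that add atoms: methylmagnesium bromide, C[Mg]Br
Why: Double Grignard addition to the ester through ketone 19 builds the dimethyl carbinol, with one equivalent of reagent held reversibly by the alkyne C–H and the stereocentre kept because addition outruns enolisation.

Step 10
Reactants: 20 (3S)-2,6-dimethyl-3-(prop-2-yn-1-yl)hept-5-en-2-ol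
Product: 21 (3S)-2,6-dimethyl-3-(prop-2-yn-1-yl)-2-(triethylsilyloxy)hept-5-ene
Conditions: Et3SiOTf, 2,6-lutidine, CH2Cl2, −78 → 0 °C
Reagents that add atoms: triethylsilyl triflate, CC[Si](CC)(CC)OS(=O)(=O)C(F)(F)F
Why: A silyl triflate with a hindered pyridine base is the standard silylation of a tertiary alcohol and leaves the terminal alkyne and the trisubstituted alkene alone.

Step 11
Reactants: 21 (3S)-2,6-dimethyl-3-(prop-2-yn-1-yl)-2-(triethylsilyloxy)hept-5-ene
Product: 24 (4S)-7-methyl-4-[2-(triethylsilyloxy)propan-2-yl]-1-(triisopropylsilyloxy)oct-6-en-1-yne, via lithium acetylide 22 (not isolated), via lithium ynolate 23 (not isolated)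
Conditions: n-BuLi, THF, −78 °C; t-BuOOLi (from t-BuOOH, LiN(SiMe3)2), −78 → 0 °C; i-Pr3SiOTf, −78 → 0 °C
Reagents that add atoms: tert-butyl hydroperoxide, CC(C)(C)OO; triisopropylsilyl triflate, CC(C)[Si](OS(=O)(=O)C(F)(F)F)(C(C)C)C(C)C; n-butyllithium, [Li]CCCC (lithium retained only in 22 and 23)
Why: The lithium acetylide is oxidised by lithium tert-butyl peroxide, an electrophilic oxygen donor, to lithium ynolate 23 (acetylide-to-ynolate oxidation), which the bulky silyl triflate traps on oxygen to give the siloxyalkyne.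

Step 12
Reactants: 11 (2S)-2-[2,4-bis(tert-butyldimethylsilyloxy)phenyl]-6-(diazoacetyl)-2,3-dihydro-4H-pyran-4-one; 24 (4S)-7-methyl-4-[2-(triethylsilyloxy)propan-2-yl]-1-(triisopropylsilyloxy)oct-6-en-1-yne (1.5 equiv)
Product: 29 (2S)-2-[2,4-bis(tert-butyldimethylsilyloxy)phenyl]-5-hydroxy-6-[(2S)-5-methyl-2-[2-(triethylsilyloxy)propan-2-yl]hex-4-en-1-yl]-7-(triisopropylsilyloxy)-2,3-dihydro-4H-chromen-4-one, via vinylketene 25 (not isolated), via vinylcyclobutenone 26 (not isolated), via dienylketene 27 (not isolated), via cyclohexadienone 28 (not isolated)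
Conditions: hν (medium-pressure Hg lamp, Pyrex filter, >300 nm), degassed ClCH2CH2Cl, 20 °C; then 80 °C, dark
Reagents that add atoms: none
Why: Irradiation expels N2 from 11 and the carbon that becomes C8a shifts from the acyl carbon (future C5) to the carbene carbon (future C8) in a Wolff rearrangement, giving vinylketene 25. The nucleophilic carbon of siloxyalkyne 24, which bears the side chain, attacks the ketene carbonyl carbon and the siloxy carbon bonds to the ketene α-carbon, a [2+2] cycloaddition that forms C5–C6 and C7–C8 in cyclobutenone 26. Cyclobutenone 26 opens by 4π electrocyclic cleavage of its C5–C8 bond to dienylketene 27, and ring A closes by thermal disrotatory 6π electrocyclisation that joins C5 to C4a, after which cyclohexadienone 28 tautomerises to phenol 29. The closest known reaction type is the Danheiser benzannulation of α-diazo enones with trialkylsiloxyalkynes, which gives resorcinol monosilyl ethers with the alkyne substituent between the two oxygens. No lasting stereocentre is formed, because the sp3 carbons of 26 and 28 are planarised on aromatisation, and C2 and the side-chain centre are spectators of neutral pericyclic steps. The step needs regiocontrol in the [2+2] event, which the oxygen-polarised alkyne provides so that the alkyl group lands at C6 between C5–OH and C7–OTIPS, and it needs C4a to be reachable, which the ring alkene of 11 ensures by holding C4a–H cis to the ketene-bearing carbon and the C4 carbonyl away from the ketene.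

Step 13
Reactants: 29 (2S)-2-[2,4-bis(tert-butyldimethylsilyloxy)phenyl]-5-hydroxy-6-[(2S)-5-methyl-2-[2-(triethylsilyloxy)propan-2-yl]hex-4-en-1-yl]-7-(triisopropylsilyloxy)-2,3-dihydro-4H-chromen-4-one
Product: 30 (2S)-2-[2,4-bis(tert-butyldimethylsilyloxy)phenyl]-5-methoxy-6-[(2S)-5-methyl-2-[2-(triethylsilyloxy)propan-2-yl]hex-4-en-1-yl]-7-(triisopropylsilyloxy)-2,3-dihydro-4H-chromen-4-one
Conditions: MeI, Ag2O, 4 Å MS, CH2Cl2, 40 °C, dark
Reagents that add atoms: methyl iodide, CI
Why: Purdie methylation with MeI and Ag2O etherifies the only free hydroxyl, the chelated C5 phenol, without the soluble base that would open ring C by retro-oxa-Michael reaction and racemise C2.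

Step 14
Reactants: 30 (2S)-2-[2,4-bis(tert-butyldimethylsilyloxy)phenyl]-5-methoxy-6-[(2S)-5-methyl-2-[2-(triethylsilyloxy)propan-2-yl]hex-4-en-1-yl]-7-(triisopropylsilyloxy)-2,3-dihydro-4H-chromen-4-one
Product: 31 (2S)-2-(2,4-dihydroxyphenyl)-7-hydroxy-6-[(2S)-2-(2-hydroxypropan-2-yl)-5-methylhex-4-en-1-yl]-5-methoxy-2,3-dihydro-4H-chromen-4-one
Conditions: Bu4NF, AcOH (1:1), THF, 0 → 23 °C
Reagents that add atoms: none
Why: Fluoride-mediated desilylation cleaves the three aryl silyl ethers and the tertiary triethylsilyl ether, and the acetic acid buffer keeps the freed phenols protonated so that ring C does not open, while no strong acid is present that could cyclise the tertiary alcohol onto ring A or the alkene.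

**Compound list**

1 | 2,4-dihydroxybenzaldehyde | O=Cc1ccc(O)cc1O | starting material
2 | 2,4-bis(tert-butyldimethylsilyloxy)benzaldehyde | O=Cc1ccc(O[Si](C)(C)C(C)(C)C)cc1O[Si](C)(C)C(C)(C)C | intermediate
3 | methyl 2,4-dioxopentanoate | COC(=O)C(=O)CC(C)=O | starting material
4 | methyl (2Z)-4-oxo-2-(trimethylsilyloxy)pent-2-enoate | COC(=O)/C(O[Si](C)(C)C)=C/C(C)=O | intermediate
5 | methyl (2Z)-2,4-bis(trimethylsilyloxy)penta-2,4-dienoate | COC(=O)/C(O[Si](C)(C)C)=C/C(=C)O[Si](C)(C)C | intermediate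
6 | methyl (2Z,6S)-6-[2,4-bis(tert-butyldimethylsilyloxy)phenyl]-4-oxo-2,6-bis(trimethylsilyloxy)hex-2-enoate | COC(=O)/C(O[Si](C)(C)C)=C/C(=O)C[C@H](O[Si](C)(C)C)c1ccc(O[Si](C)(C)C(C)(C)C)cc1O[Si](C)(C)C(C)(C)C | intermediate
7 | methyl (2S)-2-[2,4-bis(tert-butyldimethylsilyloxy)phenyl]-4-oxo-3,4-dihydro-2H-pyran-6-carboxylate | COC(=O)C1=CC(=O)C[C@@H](c2ccc(O[Si](C)(C)C(C)(C)C)cc2O[Si](C)(C)C(C)(C)C)O1 | intermediate
8 | trimethylstannyl (2S)-2-[2,4-bis(tert-butyldimethylsilyloxy)phenyl]-4-oxo-3,4-dihydro-2H-pyran-6-carboxylate | C[Sn](C)(C)OC(=O)C1=CC(=O)C[C@@H](c2ccc(O[Si](C)(C)C(C)(C)C)cc2O[Si](C)(C)C(C)(C)C)O1 | intermediate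
9 | (2S)-2-[2,4-bis(tert-butyldimethylsilyloxy)phenyl]-4-oxo-3,4-dihydro-2H-pyran-6-carboxylic acid | OC(=O)C1=CC(=O)C[C@@H](c2ccc(O[Si](C)(C)C(C)(C)C)cc2O[Si](C)(C)C(C)(C)C)O1 | intermediate
10 | isobutyl carbonic anhydride of acid 9 | CC(C)COC(=O)OC(=O)C1=CC(=O)C[C@@H](c2ccc(O[Si](C)(C)C(C)(C)C)cc2O[Si](C)(C)C(C)(C)C)O1 | intermediate
11 | (2S)-2-[2,4-bis(tert-butyldimethylsilyloxy)phenyl]-6-(diazoacetyl)-2,3-dihydro-4H-pyran-4-one | [N-]=[N+]=CC(=O)C1=CC(=O)C[C@@H](c2ccc(O[Si](C)(C)C(C)(C)C)cc2O[Si](C)(C)C(C)(C)C)O1 | intermediate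
12 | 5-methylhex-4-enoic acid | CC(C)=CCCC(=O)O | starting material
13 | (4R)-4-benzyl-1,3-oxazolidin-2-one | O=C1N[C@H](Cc2ccccc2)CO1 | starting material
14 | 5-methylhex-4-enoic pivalic anhydride | CC(C)=CCCC(=O)OC(=O)C(C)(C)C | intermediate
15 | (4R)-4-benzyl-3-(5-methylhex-4-enoyl)-1,3-oxazolidin-2-one | CC(C)=CCCC(=O)N1[C@H](Cc2ccccc2)COC1=O | intermediate
16 | sodium (Z)-enolate of imide 15 | CC(C)=CC/C=C(\[O-])N1[C@H](Cc2ccccc2)COC1=O.[Na+] | intermediate
17 | (4R)-4-benzyl-3-[(2S)-5-methyl-2-(prop-2-yn-1-yl)hex-4-enoyl]-1,3-oxazolidin-2-one | C#CC[C@H](CC=C(C)C)C(=O)N1[C@H](Cc2ccccc2)COC1=O | intermediate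
18 | benzyl (2S)-5-methyl-2-(prop-2-yn-1-yl)hex-4-enoate | C#CC[C@H](CC=C(C)C)C(=O)OCc1ccccc1 | intermediate
19 | (3S)-6-methyl-3-(prop-2-yn-1-yl)hept-5-en-2-one | C#CC[C@H](CC=C(C)C)C(C)=O | intermediate
20 | (3S)-2,6-dimethyl-3-(prop-2-yn-1-yl)hept-5-en-2-ol | C#CC[C@H](CC=C(C)C)C(C)(C)O | intermediate
21 | (3S)-2,6-dimethyl-3-(prop-2-yn-1-yl)-2-(triethylsilyloxy)hept-5-ene | C#CC[C@H](CC=C(C)C)C(C)(C)O[Si](CC)(CC)CC | intermediate
22 | lithium acetylide of alkyne 21 | [Li]C#CC[C@H](CC=C(C)C)C(C)(C)O[Si](CC)(CC)CC | intermediate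
23 | lithium (4S)-7-methyl-4-[2-(triethylsilyloxy)propan-2-yl]oct-6-en-1-yn-1-olate | [Li+].[O-]C#CC[C@H](CC=C(C)C)C(C)(C)O[Si](CC)(CC)CC | intermediate
24 | (4S)-7-methyl-4-[2-(triethylsilyloxy)propan-2-yl]-1-(triisopropylsilyloxy)oct-6-en-1-yne | CC(C)[Si](OC#CC[C@H](CC=C(C)C)C(C)(C)O[Si](CC)(CC)CC)(C(C)C)C(C)C | intermediate
25 | (2S)-2-[2,4-bis(tert-butyldimethylsilyloxy)phenyl]-6-(2-oxoethenyl)-2,3-dihydro-4H-pyran-4-one (vinylketene) | O=C=CC1=CC(=O)C[C@@H](c2ccc(O[Si](C)(C)C(C)(C)C)cc2O[Si](C)(C)C(C)(C)C)O1 | intermediate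
26 | 4-(pyranon-6-yl)-2-(side chain)-3-(triisopropylsilyloxy)cyclobut-2-en-1-one (ring carbon 4 unassigned) | O=C1C(C[C@H](CC=C(C)C)C(C)(C)O[Si](CC)(CC)CC)=C(O[Si](C(C)C)(C(C)C)C(C)C)C1C1=CC(=O)C[C@@H](c2ccc(O[Si](C)(C)C(C)(C)C)cc2O[Si](C)(C)C(C)(C)C)O1 | intermediate
27 | dienylketene from ring opening of 26 (C5=C6 ketene, C7=C8 alkene with C6 and C8a cis) | O=C=C(C[C@H](CC=C(C)C)C(C)(C)O[Si](CC)(CC)CC)/C(O[Si](C(C)C)(C(C)C)C(C)C)=C\C1=CC(=O)C[C@@H](c2ccc(O[Si](C)(C)C(C)(C)C)cc2O[Si](C)(C)C(C)(C)C)O1 | intermediate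
28 | 4a-H cyclohexa-2,4-dienone tautomer of 29 (C4a unassigned) | O=C1C(C[C@H](CC=C(C)C)C(C)(C)O[Si](CC)(CC)CC)=C(O[Si](C(C)C)(C(C)C)C(C)C)C=C2O[C@H](c3ccc(O[Si](C)(C)C(C)(C)C)cc3O[Si](C)(C)C(C)(C)C)CC(=O)C12 | intermediate
29 | (2S)-2-[2,4-bis(tert-butyldimethylsilyloxy)phenyl]-5-hydroxy-6-[(2S)-5-methyl-2-[2-(triethylsilyloxy)propan-2-yl]hex-4-en-1-yl]-7-(triisopropylsilyloxy)-2,3-dihydro-4H-chromen-4-one | Oc1c(C[C@H](CC=C(C)C)C(C)(C)O[Si](CC)(CC)CC)c(O[Si](C(C)C)(C(C)C)C(C)C)cc2c1C(=O)C[C@@H](c1ccc(O[Si](C)(C)C(C)(C)C)cc1O[Si](C)(C)C(C)(C)C)O2 | intermediate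
30 | (2S)-2-[2,4-bis(tert-butyldimethylsilyloxy)phenyl]-5-methoxy-6-[(2S)-5-methyl-2-[2-(triethylsilyloxy)propan-2-yl]hex-4-en-1-yl]-7-(triisopropylsilyloxy)-2,3-dihydro-4H-chromen-4-one | COc1c(C[C@H](CC=C(C)C)C(C)(C)O[Si](CC)(CC)CC)c(O[Si](C(C)C)(C(C)C)C(C)C)cc2c1C(=O)C[C@@H](c1ccc(O[Si](C)(C)C(C)(C)C)cc1O[Si](C)(C)C(C)(C)C)O2 | intermediate
31 | (2S)-2-(2,4-dihydroxyphenyl)-7-hydroxy-6-[(2S)-2-(2-hydroxypropan-2-yl)-5-methylhex-4-en-1-yl]-5-methoxy-2,3-dihydro-4H-chromen-4-one | COc1c(C[C@H](CC=C(C)C)C(C)(C)O)c(O)cc2c1C(=O)C[C@@H](c1ccc(O)cc1O)O2 | target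

**Step count and risk**

Total step count: 14. Longest linear sequence: 9 steps (steps 6–11, then 12–14) from 5-methylhex-4-enoic acid. The ring B/ring C branch is 7 steps (1, 3, 4, 5, 12, 13, 14), and step 2 is a one-step side branch.

Steps most likely to fail:

1. Step 12. The diazoketone, the ring C enone and the 5-hydroxyflavanone product absorb in the same region. Secondary photochemistry may therefore outrun capture of the ketene by a hindered alkyne: light-driven opening of ring C with loss of C2 integrity, or enone–alkyne photocycloaddition. The ketene may also acylate the product phenol.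
   Fallback, from 11 back to 29: the ketene is generated thermally, without light, in the presence of the alkyne. Wolff rearrangement of 11 alone with PhCO2Ag and Et3N in THF–water in the dark hydrates ketene 25 at once to 2-[(2S)-2-[2,4-bis(tert-butyldimethylsilyloxy)phenyl]-4-oxo-3,4-dihydro-2H-pyran-6-yl]acetic acid F1, which is kept cold because it is a vinylogous β-keto acid. Oxalyl chloride with catalytic DMF in CH2Cl2 at 0 °C gives 2-[(2S)-2-[2,4-bis(tert-butyldimethylsilyloxy)phenyl]-4-oxo-3,4-dihydro-2H-pyran-6-yl]acetyl chloride F2. Slow addition of F2 to Et3N and 24 in toluene at 23 → 80 °C regenerates ketene 25 by dehydrochlorination, and the same cycloaddition, ring opening and electrocyclisation should deliver 29, where the route is rejoined.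

2. Step 3. Turnover may be slow, because the aldehyde is electron-rich and ortho-substituted and the nucleophilic terminus of the diene is deactivated by the conjugated ester. Facial selectivity may be poor, and ionisation at the electron-rich benzylic carbinol during the acid cyclisation may erode the enantiomeric purity.
   Fallback, from 2 back to 7: Brown methallylation of 2 with the methallylborane made from (−)-B-methoxydiisopinocampheylborane and methallylmagnesium chloride (Et2O, −78 °C, NaBO3 work-up) should give (1S)-1-[2,4-bis(tert-butyldimethylsilyloxy)phenyl]-3-methylbut-3-en-1-ol F3 by Si-face attack. Et3SiCl and imidazole give (1S)-1-[2,4-bis(tert-butyldimethylsilyloxy)phenyl]-3-methyl-1-(triethylsilyloxy)but-3-ene F4. Johnson–Lemieux cleavage (catalytic OsO4, NaIO4, 2,6-lutidine, dioxane–water) gives (4S)-4-[2,4-bis(tert-butyldimethylsilyloxy)phenyl]-4-(triethylsilyloxy)butan-2-one F5. Kinetic deprotonation of the methyl group (LiN(SiMe3)2, THF, −78 °C) and Claisen condensation with dimethyl oxalate give methyl (6S)-6-[2,4-bis(tert-butyldimethylsilyloxy)phenyl]-2,4-dioxo-6-(triethylsilyloxy)hexanoate F6. CF3CO2H in wet CH2Cl2 at 0 °C removes the secondary silyl ether and cyclodehydrates to 7.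

3. Step 5. Diazomethane may add as a dipole across the doubly activated ring alkene, or attack the carbonate carbonyl of the mixed anhydride and return the acid as its methyl ester.
   Fallback, from 9 back to 11: the diazo group is introduced by diazo transfer to a methyl ketone instead of by acylation of diazomethane. Oxalyl chloride with catalytic DMF gives (2S)-2-[2,4-bis(tert-butyldimethylsilyloxy)phenyl]-4-oxo-3,4-dihydro-2H-pyran-6-carbonyl chloride F7. Stille coupling with Me4Sn (catalytic PhCH2PdCl(PPh3)2, THF, 65 °C) gives (2S)-6-acetyl-2-[2,4-bis(tert-butyldimethylsilyloxy)phenyl]-2,3-dihydro-4H-pyran-4-one F8. Kinetic enolisation of the acetyl methyl, which is more acidic and less hindered than C3–H2 (LiN(SiMe3)2, THF, −78 °C), and trapping with CF3CO2CH2CF3 give 1-[(2S)-2-[2,4-bis(tert-butyldimethylsilyloxy)phenyl]-4-oxo-3,4-dihydro-2H-pyran-6-yl]-4,4,4-trifluorobutane-1,3-dione F9. Detrifluoroacetylative diazo transfer (MeSO2N3, Et3N, H2O, MeCN, 23 °C) gives 11.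

**Further compounds**

F1 | step 12 | 2-[(2S)-2-[2,4-bis(tert-butyldimethylsilyloxy)phenyl]-4-oxo-3,4-dihydro-2H-pyran-6-yl]acetic acid | OC(=O)CC1=CC(=O)C[C@@H](c2ccc(O[Si](C)(C)C(C)(C)C)cc2O[Si](C)(C)C(C)(C)C)O1
F2 | step 12 | 2-[(2S)-2-[2,4-bis(tert-butyldimethylsilyloxy)phenyl]-4-oxo-3,4-dihydro-2H-pyran-6-yl]acetyl chloride | ClC(=O)CC1=CC(=O)C[C@@H](c2ccc(O[Si](C)(C)C(C)(C)C)cc2O[Si](C)(C)C(C)(C)C)O1
F3 | step 3 | (1S)-1-[2,4-bis(tert-butyldimethylsilyloxy)phenyl]-3-methylbut-3-en-1-ol | C=C(C)C[C@H](O)c1ccc(O[Si](C)(C)C(C)(C)C)cc1O[Si](C)(C)C(C)(C)C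
F4 | step 3 | (1S)-1-[2,4-bis(tert-butyldimethylsilyloxy)phenyl]-3-methyl-1-(triethylsilyloxy)but-3-ene | C=C(C)C[C@H](O[Si](CC)(CC)CC)c1ccc(O[Si](C)(C)C(C)(C)C)cc1O[Si](C)(C)C(C)(C)C
F5 | step 3 | (4S)-4-[2,4-bis(tert-butyldimethylsilyloxy)phenyl]-4-(triethylsilyloxy)butan-2-one | CC(=O)C[C@H](O[Si](CC)(CC)CC)c1ccc(O[Si](C)(C)C(C)(C)C)cc1O[Si](C)(C)C(C)(C)C
F6 | step 3 | methyl (6S)-6-[2,4-bis(tert-butyldimethylsilyloxy)phenyl]-2,4-dioxo-6-(triethylsilyloxy)hexanoate | COC(=O)C(=O)CC(=O)C[C@H](O[Si](CC)(CC)CC)c1ccc(O[Si](C)(C)C(C)(C)C)cc1O[Si](C)(C)C(C)(C)C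
F7 | step 5 | (2S)-2-[2,4-bis(tert-butyldimethylsilyloxy)phenyl]-4-oxo-3,4-dihydro-2H-pyran-6-carbonyl chloride | ClC(=O)C1=CC(=O)C[C@@H](c2ccc(O[Si](C)(C)C(C)(C)C)cc2O[Si](C)(C)C(C)(C)C)O1
F8 | step 5 | (2S)-6-acetyl-2-[2,4-bis(tert-butyldimethylsilyloxy)phenyl]-2,3-dihydro-4H-pyran-4-one | CC(=O)C1=CC(=O)C[C@@H](c2ccc(O[Si](C)(C)C(C)(C)C)cc2O[Si](C)(C)C(C)(C)C)O1
F9 | step 5 | 1-[(2S)-2-[2,4-bis(tert-butyldimethylsilyloxy)phenyl]-4-oxo-3,4-dihydro-2H-pyran-6-yl]-4,4,4-trifluorobutane-1,3-dione | FC(F)(F)C(=O)CC(=O)C1=CC(=O)C[C@@H](c2ccc(O[Si](C)(C)C(C)(C)C)cc2O[Si](C)(C)C(C)(C)C)O1
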